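**Retrosynthetic overview**
- C12–C13: reagent-controlled 2-isopropylallylboration of an (E)-2-methyl enal with a borane made from 2,3-dimethylbut-1-ene (sets 12R).
- C10=C11: cross-metathesis of a terminal olefin with methacrolein.
- Both oxirane rings: one double Shi epoxidation of a (2E,6Z)-trienol; the 6,7-oxirane forms first, then the 2,3-oxirane. The cis-6,7-oxirane requires a 6Z olefin.
- C3–C4 and C5–C6: two iodine-triggered 1,2-shifts of carbon from boron to carbon (Zweifel type) on one ethane-1,2-diyl bis(boronic ester), each inverting the alkenyl geometry.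
- Building blocks: hex-1-en-5-yne, but-2-yn-1-ol, ethylene, methacrolein, 2,3-dimethylbut-1-ene.

Assumption: the SMILES is taken literally, i.e. (2R,3R)-trans-oxirane, (6R,7S)-cis-oxirane (C5 and C8 on the same side), 10E and 12R; locants C1–C16 are those of the hexadecane name of the target.

**Route**

Step 1
Reactants: 1 hex-1-en-5-yne
Product: 3 (1E)-1-iodo-2-methylhexa-1,5-diene, via alkenylalane 2 (not isolated)
Conditions: Me3Al (2 equiv), Cp2ZrCl2 (20 mol %), CH2Cl2, 0 °C → rt; then I2, THF, −30 → 0 °C
Reagents that add atoms: trimethylaluminium, C[Al](C)C; iodine, II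
Why: Negishi zirconium-catalysed carboalumination adds CH3 and Al syn across the terminal alkyne with CH3 on the internal carbon, and iodinolysis of the C–Al bond goes with retention, so iodine is cis to the methyl group (E); the isolated vinyl group is inert to Me3Al/Cp2ZrCl2 at room temperature.

Step 2
Reactants: 4 but-2-yn-1-ol
Product: 6 (2Z)-3-iodobut-2-en-1-ol, via cyclic vinylalanate 5 (not isolated)
Conditions: NaAlH2(OCH2CH2OMe)2 (Red-Al, 1.4 equiv), Et2O, 0 °C → rt; then I2, THF, −78 → 0 °C
Reagents that add atoms: iodine, II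
Why: Hydroxyl-directed trans-hydroalumination of the propargylic alcohol puts aluminium on C3 cis to the CH2O arm inside a five-membered alkoxyalanate, and iodinolysis with retention gives the (Z)-iodide.

Step 3
Reactants: 7 ethylene
Product: 8 1,2-bis(4,4,5,5-tetramethyl-1,3,2-dioxaborolan-2-yl)ethane
Conditions: B2pin2, Pt(dba)2 (3 mol %), toluene, 50 °C, ethylene (1 atm)
Reagents that add atoms: bis(pinacolato)diboron, CC1(C)OB(OC1(C)C)B1OC(C)(C)C(C)(C)O1
Why: Platinum-catalysed alkene diboration (oxidative addition of B–B to zerovalent platinum, ethylene insertion, reductive elimination) gives the two-carbon C4–C5 linchpin; no stereocentre is formed.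

Step 4
Reactants: 3 (1E)-1-iodo-2-methylhexa-1,5-diene; 6 (2Z)-3-iodobut-2-en-1-ol; 8 1,2-bis(4,4,5,5-tetramethyl-1,3,2-dioxaborolan-2-yl)ethane
Product: 14 (2E,6Z)-3,7-dimethylundeca-2,6,10-trien-1-ol, via alkenyllithium 9 (not isolated), via mono-borate 10 (not isolated), via dilithio alkoxide 11 (not isolated), via mixed bis-borate 12 (not isolated), via bis(iodoalkyl) boronate 13 (not isolated)
Conditions: 3, t-BuLi (2.0 equiv), Et2O, −78 °C; add to 8 (1.0 equiv), THF, −78 °C; 6, t-BuLi (3.0 equiv), Et2O, −78 °C, cannulate into the first flask, −78 → −40 °C; I2 (2.2 equiv), THF, −78 °C; NaOMe (6 equiv), MeOH, −78 °C → rt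
Reagents that add atoms: none
Why: Proposed new method: a hetero-bidirectional Zweifel olefination of a vicinal bis(boronic ester) through a mixed bis-borate; alkenyllithium 9 adds irreversibly to one boron of 8, and the negative charge (plus O→B chelation) of mono-borate 10 retards a second addition, so the different alkenyllithium 11 can be loaded on the other boron; I2 turns each alkenylborate into an iodonium ion that triggers an anti 1,2-shift of the bridging CH2 from boron to carbon (two 1,2-metallate rearrangements, forming C5–C6 and C3–C4), and methoxide-induced anti elimination of boron and iodine inverts each olefin geometry, so the alkenyl unit of 3 (boron cis to CH3) gives 6Z and that of 6 (boron cis to CH2O) gives 2E; the symmetric by-products carry no or two OH groups and are removed on silica; closest known reaction type: the Zweifel olefination of a mono-boronic ester with a single alkenyllithium, together with the selective mono-borate formation known for 1,2-bis(boronic esters).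

Step 5
Reactants: 14 (2E,6Z)-3,7-dimethylundeca-2,6,10-trien-1-ol
Product: 16 (2R,3R,6R,7S)-2,3:6,7-diepoxy-3,7-dimethylundec-10-en-1-ol, via monoepoxide 15 (not isolated)
Conditions: D-fructose-derived Shi ketone (1,2:4,5-di-O-isopropylidene-β-D-erythro-2,3-hexodiulo-2,6-pyranose, 60 mol %), 2KHSO5·KHSO4·K2SO4 (Oxone, 2.8 equiv), K2CO3, Bu4NHSO4 (cat.), Na2B4O7/Na2EDTA buffer (pH 10.5), MeCN–CH2(OMe)2–H2O, −10 → 0 °C
Reagents that add atoms: potassium peroxymonosulfate (from Oxone), [K+].[O-]S(=O)(=O)OO
Why: Shi asymmetric epoxidation (chiral dioxirane, spiro transition state) gives R at the CH carbon of each trisubstituted olefin, as in the (R,R)-epoxides from trans-olefins and 1-phenylcyclohexene, hence (2R,3R) from the 2E olefin and (6R,7S) from the 6Z olefin by syn oxygen transfer; the electron-richer 6,7-olefin reacts first, the vinyl group is far slower, and two catalyst-controlled events raise the ee of the major diastereomer.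

Step 6
Reactants: 16 (2R,3R,6R,7S)-2,3:6,7-diepoxy-3,7-dimethylundec-10-en-1-ol; 17 methacrolein (2-methylprop-2-enal)
Product: 18 (2E,6S,7R,10R,11R)-6,7:10,11-diepoxy-12-hydroxy-2,6,10-trimethyldodec-2-enal
Conditions: 17 (10 equiv), second-generation Hoveyda–Grubbs catalyst [(H2IMes)Cl2Ru(=CH-C6H4-2-OiPr), 5 mol %], CH2Cl2, 40 °C
Reagents that add atoms: none
Why: Olefin cross-metathesis of a type-1 terminal olefin with excess methacrolein gives the conjugated trisubstituted enal as the thermodynamic E isomer (typically > 20:1), and oxiranes and the free alcohol are inert to the ruthenium carbene.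

Step 7
Reactants: 18 (2E,6S,7R,10R,11R)-6,7:10,11-diepoxy-12-hydroxy-2,6,10-trimethyldodec-2-enal; 19 2,3-dimethylbut-1-ene
Product: 23 (2R,3R,6R,7S,10E,12R)-2,3:6,7-diepoxy-3,7,11,15-tetramethyl-14-methylidenehexadec-10-ene-1,12-diol, via allyllithium 20 (not isolated), via allylborane 21 (not isolated), via borinate 22 (not isolated)
Conditions: 19 (excess), n-BuLi, TMEDA, hexane, rt, 24 h; (+)-Ipc2BCl (from (−)-α-pinene), Et2O, −78 → 0 °C; 18 (0.4 equiv relative to 21), Et2O, −78 °C; H2NCH2CH2OH, rt
Reagents that add atoms: none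
Why: Brown asymmetric allylboration through a closed chair (Zimmerman–Traxler) transition state, in which the borane from (−)-α-pinene attacks the Re face of the enal and sets 12R under reagent control (the borane from (+)-α-pinene gives the S alcohol with benzaldehyde, which has the same priority pattern); chloride-for-allyl exchange gives a reagent free of BF3 and the ethanolamine work-up is non-oxidative, so both oxiranes survive, and the excess borane covers the free primary alcohol.

**Compound list**
1 | hex-1-en-5-yne | C#CCCC=C | starting material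
2 | dimethyl[(1E)-2-methylhexa-1,5-dien-1-yl]alane | C[Al](C)/C=C(\C)CCC=C | intermediate
3 | (1E)-1-iodo-2-methylhexa-1,5-diene | I/C=C(\C)CCC=C | intermediate
4 | but-2-yn-1-ol | CC#CCO | starting material
5 | sodium 2,2-bis(2-methoxyethoxy)-3-methyl-2,5-dihydro-1,2-oxaaluminol-2-uide (cyclic vinylalanate) | CC1=CCO[Al-]1(OCCOC)OCCOC.[Na+] | intermediate
6 | (2Z)-3-iodobut-2-en-1-ol | C/C(I)=C/CO | intermediate
7 | ethylene | C=C | starting material
8 | 1,2-bis(4,4,5,5-tetramethyl-1,3,2-dioxaborolan-2-yl)ethane | CC1(C)OB(CCB2OC(C)(C)C(C)(C)O2)OC1(C)C | intermediate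
9 | [(1E)-2-methylhexa-1,5-dien-1-yl]lithium | [Li]/C=C(\C)CCC=C | intermediate
10 | lithium [(1E)-2-methylhexa-1,5-dien-1-yl](pinacolato)[2-(pinacolatoboryl)ethyl]borate (mono-borate) | [Li+].CC1(C)O[B-](/C=C(\C)CCC=C)(CCB2OC(C)(C)C(C)(C)O2)OC1(C)C | intermediate
11 | lithium (2E)-3-lithiobut-2-en-1-olate (Li cis to CH2O, geometry of 6 retained) | C/C([Li])=C/CO[Li] | intermediate
12 | trilithium mixed bis-borate: ethane-1,2-diyl bridge, one pinacol borate carrying the (1E)-2-methylhexa-1,5-dien-1-yl group, the other the 4-oxidobut-2-en-2-yl group (boron cis to CH2O) | [Li+].[Li+].[Li+].CC1(C)O[B-](/C=C(\C)CCC=C)(CC[B-]2(/C(C)=C\C[O-])OC(C)(C)C(C)(C)O2)OC1(C)C | intermediate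
13 | lithium alkoxide of the bis(β-iodoalkyl) bis(pinacol boronate) from the double anti 1,2-shift (racemic, one diastereomer drawn, all converge on 14) | CC1(C)OB(OC1(C)C)[C@@H](CC[C@](C)(B2OC(C)(C)C(C)(C)O2)[C@H](I)C[O-])[C@@](C)(I)CCC=C.[Li+] | intermediate
14 | (2E,6Z)-3,7-dimethylundeca-2,6,10-trien-1-ol | OC/C=C(\C)CC/C=C(/C)CCC=C | intermediate
15 | (2E,6R,7S)-6,7-epoxy-3,7-dimethylundeca-2,10-dien-1-ol | C=CCC[C@]1(C)O[C@@H]1CC/C(C)=C/CO | intermediate
16 | (2R,3R,6R,7S)-2,3:6,7-diepoxy-3,7-dimethylundec-10-en-1-ol | C=CCC[C@]1(C)O[C@@H]1CC[C@@]1(C)O[C@@H]1CO | intermediate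
17 | methacrolein (2-methylprop-2-enal) | CC(=C)C=O | starting material
18 | (2E,6S,7R,10R,11R)-6,7:10,11-diepoxy-12-hydroxy-2,6,10-trimethyldodec-2-enal | O=C/C(C)=C/CC[C@]1(C)O[C@@H]1CC[C@@]1(C)O[C@@H]1CO | intermediate
19 | 2,3-dimethylbut-1-ene | CC(C)C(C)=C | starting material
20 | [2-(propan-2-yl)prop-2-en-1-yl]lithium | [Li]CC(=C)C(C)C | intermediate
21 | [2-(propan-2-yl)prop-2-en-1-yl]bis[(1S,2R,3S,5S)-2,6,6-trimethylbicyclo[3.1.1]heptan-3-yl]borane | CC(C)C(=C)CB([C@H]1C[C@H]2C[C@@H]([C@@H]1C)C2(C)C)[C@H]1C[C@H]2C[C@@H]([C@@H]1C)C2(C)C | intermediate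
22 | 12-O-[bis((1S,2R,3S,5S)-isopinocampheyl)boryl] derivative of 23 (borinate) | C=C(C[C@@H](OB([C@H]1C[C@H]2C[C@@H]([C@@H]1C)C2(C)C)[C@H]1C[C@H]2C[C@@H]([C@@H]1C)C2(C)C)/C(C)=C/CC[C@]1(C)O[C@@H]1CC[C@@]1(C)O[C@@H]1CO)C(C)C | intermediate
23 | (2R,3R,6R,7S,10E,12R)-2,3:6,7-diepoxy-3,7,11,15-tetramethyl-14-methylidenehexadec-10-ene-1,12-diol | C=C(C[C@@H](O)/C(C)=C/CC[C@]1(C)O[C@@H]1CC[C@@]1(C)O[C@@H]1CO)C(C)C | target

**Step count and risks**
Total step count: 7. Longest linear sequence: 5 steps (1 → 4 → 5 → 6 → 7); steps 2 and 3 feed step 4 in parallel.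

Step 4 (proposed new step). The risks are incomplete selectivity in loading two different alkenyl groups on the two borons, sluggish formation of the vicinal bis-borate, and interference by the lithium alkoxide next to the C–I bond of 13. The fallback sets out from 3, 6 and 8 and comes back at 14, and uses only ordinary single Zweifel olefinations. Lithium reagent 9 is added to an excess of 8 (3 equiv), and mono-borate 10 is treated with I2 and then NaOMe to give the isolated homoallylic boronic ester 4,4,5,5-tetramethyl-2-[(3Z)-4-methylocta-3,7-dien-1-yl]-1,3,2-dioxaborolane F1. Alcohol 6 is silylated (TBSCl, imidazole) to tert-butyl{[(2Z)-3-iodobut-2-en-1-yl]oxy}dimethylsilane F2. Lithiated F2 (t-BuLi) is added to F1, and I2 then NaOMe give tert-butyl{[(2E,6Z)-3,7-dimethylundeca-2,6,10-trien-1-yl]oxy}dimethylsilane F3, which Bu4NF converts into 14.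

Step 5. The risks are lower facial selectivity at the Z-trisubstituted olefin and at the allylic-alcohol olefin than for simple E olefins, which would give diastereomers that are hard to separate, and Payne equilibration at pH 10.5. The fallback sets out from 14 and comes back at 16. Sharpless asymmetric epoxidation (Ti(OiPr)4, D-(−)-diethyl tartrate, t-BuOOH, 4 Å sieves, CH2Cl2, −20 °C) gives [(2R,3R)-3-methyl-3-[(3Z)-4-methylocta-3,7-dien-1-yl]oxiran-2-yl]methanol F4 with titanium–tartrate control of the 2,3-oxirane. A single Shi epoxidation of the remaining 6Z olefin with the same D-fructose-derived ketone then gives 16. This addresses the 2,3-oxirane only; the 6,7-oxirane still relies on the Shi step.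

Step 7. The risks are consumption of the allylborane by the free primary alcohol, Lewis-acid opening of the trisubstituted oxiranes by residual chloroborane, and a 12-epimer that is hard to remove. The fallback sets out from 16 and comes back at 23, and moves the stereo-defining allylboration onto a simple aldehyde. Allylborane 21 (made as in step 7) is added to methacrolein 17 at −78 °C, and ethanolamine work-up gives (3R)-2,6-dimethyl-5-methylidenehept-1-en-3-ol F5. Cross-metathesis of 16 with excess F5 (second-generation Hoveyda–Grubbs catalyst, CH2Cl2, 40 °C) at its less hindered 2-methylallyl olefin then gives 23 directly, with the E/Z isomers separated by chromatography.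

**Further compounds**
F1 | step 4 | 4,4,5,5-tetramethyl-2-[(3Z)-4-methylocta-3,7-dien-1-yl]-1,3,2-dioxaborolane | CC1(C)OB(CC/C=C(/C)CCC=C)OC1(C)C
F2 | step 4 | tert-butyl{[(2Z)-3-iodobut-2-en-1-yl]oxy}dimethylsilane | C/C(I)=C/CO[Si](C)(C)C(C)(C)C
F3 | step 4 | tert-butyl{[(2E,6Z)-3,7-dimethylundeca-2,6,10-trien-1-yl]oxy}dimethylsilane | CC(C)(C)[Si](C)(C)OC/C=C(\C)CC/C=C(/C)CCC=C
F4 | step 5 | [(2R,3R)-3-methyl-3-[(3Z)-4-methylocta-3,7-dien-1-yl]oxiran-2-yl]methanol | C=CCC/C(C)=C\CC[C@@]1(C)O[C@@H]1CO
F5 | step 7 | (3R)-2,6-dimethyl-5-methylidenehept-1-en-3-ol | C=C(C)[C@H](O)CC(=C)C(C)C
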